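**Retrosynthetic overview**
1. Target 11 ⇒ dehydrogenation of the C6–C7 bridge of dihydro keto ester 10 ⇒ C13 glyoxylation (oxalyl chloride, then MeOH) of dihydropentacycle 8.
2. 8 ⇒ Fischer indole disconnection of the NH-indole ⇒ tricyclic ketone 5 + phenylhydrazine.
3. 5 ⇒ intramolecular Friedel–Crafts acylation at indole C2 ⇒ acid 4 ⇒ N-alkylation of 6-bromoindole with ethyl 4-bromobutanoate.
4. Ring order: bought bromoindole → central six-membered N-ring (step 2) → second indole (step 3) → aromatisation of the central ring last (step 5).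

Assumption: the target (3-bromohomofascaplysin B skeleton) has no stereocentre, so it is achiral and no stereocontrol is needed; the SMILES is taken as written.

**Step 1**
Reactants: 1 6-bromo-1H-indole; 2 ethyl 4-bromobutanoate
Product: 4 4-(6-bromo-1H-indol-1-yl)butanoic acid, via ethyl ester 3 (not isolated)
Conditions: NaH, DMF, 0 °C to rt; then 2 M aq NaOH, MeOH, 60 °C; then aq HCl to pH 2
Reagents that add atoms: sodium hydroxide, [Na+].[OH-]
Why: The sodium indolide is N-alkylated by the primary bromide (SN2 substitution) and the ester is saponified in the same pot; no stereocentre is formed.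

**Step 2**
Reactants: 4 4-(6-bromo-1H-indol-1-yl)butanoic acid
Product: 5 3-bromo-7,8-dihydropyrido[1,2-a]indol-9(6H)-one
Conditions: polyphosphoric acid (PPA), 90 °C, 2 h; ice-water quench
Reagents that add atoms: none
Why: Intramolecular Friedel–Crafts acylation can only reach indole C2 through a six-membered ring (C3 is out of reach, C7 would need a seven-membered ring), and the 2-acylindole product is deactivated against further reaction.

**Step 3**
Reactants: 5 3-bromo-7,8-dihydropyrido[1,2-a]indol-9(6H)-one; 6 phenylhydrazine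
Product: 8 3-bromo-6,7-dihydro-12H-pyrido[1,2-a:3,4-b']diindole, via phenylhydrazone 7 (not isolated)
Conditions: PhNHNH2, AcOH, 80 °C, 1 h; then conc. HCl, 100 °C, 2 h, N2
Reagents that add atoms: none
Why: Fischer indole synthesis, in which the hydrazone can tautomerise only toward C8, so the [3,3]-sigmatropic shift, ring closure and loss of ammonia place the new indole C2 on C9 and C3 on C8, as in the conversion of 1-oxotetrahydrocarbazoles into indolocarbazoles.

**Step 4**
Reactants: 8 3-bromo-6,7-dihydro-12H-pyrido[1,2-a:3,4-b']diindole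
Product: 10 methyl 2-(3-bromo-6,7-dihydro-12H-pyrido[1,2-a:3,4-b']diindol-13-yl)-2-oxoacetate, via glyoxylyl chloride 9 (not isolated)
Conditions: (COCl)2 (1.2 equiv), THF, 0 °C, 1 h; then MeOH, 0 °C to rt
Reagents that add atoms: oxalyl chloride, ClC(=O)C(=O)Cl; methanol, CO
Why: Indole glyoxylation (electrophilic aromatic acylation) at C13, the only free pyrrole-type CH of the N-alkyl-2-indolylindole, followed by methanolysis of the acid chloride.

**Step 5**
Reactants: 10 methyl 2-(3-bromo-6,7-dihydro-12H-pyrido[1,2-a:3,4-b']diindol-13-yl)-2-oxoacetate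
Product: 11 methyl 2-(3-bromo-12H-pyrido[1,2-a:3,4-b']diindol-13-yl)-2-oxoacetate (target)
Conditions: DDQ (1.3 equiv), dry 1,4-dioxane, 80 °C, N2
Reagents that add atoms: none
Why: DDQ dehydrogenation by hydride abstraction from C7 (benzylic to C3 of the NH-indole) and proton loss from C6 gives the fully conjugated central ring, while the C13 keto ester shields the nucleus from over-oxidation.

**Compound list**
1 | 6-bromo-1H-indole | Brc1ccc2cc[nH]c2c1 | starting material
2 | ethyl 4-bromobutanoate | CCOC(=O)CCCBr | starting material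
3 | ethyl 4-(6-bromo-1H-indol-1-yl)butanoate | CCOC(=O)CCCn1ccc2ccc(Br)cc21 | intermediate (not isolated)
4 | 4-(6-bromo-1H-indol-1-yl)butanoic acid | OC(=O)CCCn1ccc2ccc(Br)cc21 | intermediate
5 | 3-bromo-7,8-dihydropyrido[1,2-a]indol-9(6H)-one | O=C1CCCn2c1cc1ccc(Br)cc12 | intermediate
6 | phenylhydrazine | NNc1ccccc1 | starting material
7 | 3-bromo-7,8-dihydropyrido[1,2-a]indol-9(6H)-one phenylhydrazone | Brc1ccc2cc3C(=NNc4ccccc4)CCCn3c2c1 | intermediate (not isolated)
8 | 3-bromo-6,7-dihydro-12H-pyrido[1,2-a:3,4-b']diindole | Brc1ccc2cc3-c4[nH]c5ccccc5c4CCn3c2c1 | intermediate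
9 | 2-(3-bromo-6,7-dihydro-12H-pyrido[1,2-a:3,4-b']diindol-13-yl)-2-oxoacetyl chloride | O=C(Cl)C(=O)c1c2ccc(Br)cc2n2CCc3c4ccccc4[nH]c3c12 | intermediate (not isolated)
10 | methyl 2-(3-bromo-6,7-dihydro-12H-pyrido[1,2-a:3,4-b']diindol-13-yl)-2-oxoacetate | COC(=O)C(=O)c1c2ccc(Br)cc2n2CCc3c4ccccc4[nH]c3c12 | intermediate
11 | methyl 2-(3-bromo-12H-pyrido[1,2-a:3,4-b']diindol-13-yl)-2-oxoacetate | COC(=O)C(=O)c1c2ccc(Br)cc2n2ccc3c4ccccc4[nH]c3c12 | target

**Totals**
Total step count: 5. Longest linear sequence: 5 steps (1 → 4 → 5 → 8 → 10 → 11).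

**Three steps most likely to fail, with fallbacks**

Step 2 (PPA acylation at C2 with a free C3; risk of acid-induced indole oligomerisation or low conversion). The fallback replaces the electrophilic ring closure by an anionic one. It sets out from compound 2, which N-alkylates purchased ethyl 6-bromo-1H-indole-2-carboxylate (CCOC(=O)c1cc2ccc(Br)cc2[nH]1; K2CO3, DMF, 60 °C) to give ethyl 6-bromo-1-(4-ethoxy-4-oxobutyl)-1H-indole-2-carboxylate F1. Dieckmann condensation (KOtBu, THF, 0 °C to rt) then gives racemic, enolisable ethyl 3-bromo-9-oxo-6,7,8,9-tetrahydropyrido[1,2-a]indole-8-carboxylate F2. Acid hydrolysis with decarboxylation (AcOH, conc. HCl, reflux) comes back to the route at compound 5.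

Step 3 (Fischer indolisation on a deactivated 2-acylindole ketone; risk of sluggish hydrazone formation or decomposition of the electron-rich product in hot acid). The fallback builds the second indole by nitroarylation and reductive cyclisation instead. It sets out from compound 5: the sodium enolate (NaH, DMF, 0 °C to rt) displaces fluoride from 1-fluoro-2-nitrobenzene (nucleophilic aromatic substitution) to give racemic 3-bromo-8-(2-nitrophenyl)-7,8-dihydropyrido[1,2-a]indol-9(6H)-one F3. Fe powder in AcOH at 80 °C reduces the nitro group to racemic 8-(2-aminophenyl)-3-bromo-7,8-dihydropyrido[1,2-a]indol-9(6H)-one F4, which is not isolated and cyclodehydrates in the same pot, coming back to the route at compound 8. The aryl bromide is untouched by these conditions.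

Step 5 (DDQ dehydrogenation of the acylated, less electron-rich nucleus; risk of incomplete conversion or oxygenation at C7 if moisture is present). The fallback reverses the order of oxidation and acylation. It sets out from compound 8: chloranil (1.1 equiv, toluene, 80 °C) dehydrogenates the more electron-rich unacylated nucleus to 3-bromo-12H-pyrido[1,2-a:3,4-b']diindole F5. (COCl)2 in THF at 0 °C then gives 2-(3-bromo-12H-pyrido[1,2-a:3,4-b']diindol-13-yl)-2-oxoacetyl chloride F6 (not isolated), and a MeOH quench comes back to the route at compound 11, the target.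

**Further compounds**
F1 | step 2 | ethyl 6-bromo-1-(4-ethoxy-4-oxobutyl)-1H-indole-2-carboxylate | CCOC(=O)CCCn1c(C(=O)OCC)cc2ccc(Br)cc21
F2 | step 2 | ethyl 3-bromo-9-oxo-6,7,8,9-tetrahydropyrido[1,2-a]indole-8-carboxylate (racemic) | CCOC(=O)C1CCn2c(C1=O)cc1ccc(Br)cc12
F3 | step 3 | 3-bromo-8-(2-nitrophenyl)-7,8-dihydropyrido[1,2-a]indol-9(6H)-one (racemic) | O=C1C(c2ccccc2[N+](=O)[O-])CCn2c1cc1ccc(Br)cc12
F4 | step 3 | 8-(2-aminophenyl)-3-bromo-7,8-dihydropyrido[1,2-a]indol-9(6H)-one (racemic) | Nc1ccccc1C1CCn2c(C1=O)cc1ccc(Br)cc12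
F5 | step 5 | 3-bromo-12H-pyrido[1,2-a:3,4-b']diindole | Brc1ccc2cc3c4[nH]c5ccccc5c4ccn3c2c1
F6 | step 5 | 2-(3-bromo-12H-pyrido[1,2-a:3,4-b']diindol-13-yl)-2-oxoacetyl chloride | O=C(Cl)C(=O)c1c2ccc(Br)cc2n2ccc3c4ccccc4[nH]c3c12
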